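The numbers of this flask stand for no real mixture, and the outcome is calculated.

I started from a balance that held throughout: each G charged stood as G, G.Z or X, so G.Z was a share of what X had not taken.

G 0.80 M; L 200 mM (held); time 8.0 h
    L ⇌ Z, rate k1*(csat - [Z]) (k1 = 0.30 h⁻¹, csat = 200 mM)
    G + Z ⇌ G.Z (K2 = 4.2 M⁻¹, k2 = 2.7 M⁻¹ h⁻¹)
    G → X (k3 = 0.045 h⁻¹)
    Z ⇌ Q (K4 = 2.9, k4 = 0.16 h⁻¹)
- at the start none of Z is dissolved
- run time (flask): 8.0 h
- amount of G.Z at 8.0 h, in percent of the G charged
- concentration of Z in solution at 2.0 h, in percent of saturation
- the change that raises the amount of G.Z at 8.0 h, in percent of the G charged most ("none" if none brings more than 2 percentage points) (gamma / alpha / none)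
- amount of G.Z at 8.0 h, in percent of the G charged, after gamma

Could binding keep pace with the gas? By its back step alone, G.Z had a half-life of 1.08 h, shorter than the 2.31 h of transfer, so I treated binding as a quasi-equilibrium. Then G.Z/G followed s, the fraction of saturation reached by Z, through the saturation quotient B, the equilibrium constant of binding times the saturation concentration, 0.840: G.Z/G = B·s.

How far had s climbed in this flask? I counted 3.4 bound Z for each free Z, the equilibrium ratio at the charged G, and held that ratio for the whole run. Setting aside the return from Q, my estimate therefore had s rise toward 65.2% with a time constant of 9.48 h, and it put s at 37.2% at 8.0 h.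

What did that give? With q = B·s = 0.312 taken for the whole run, and X drawing on free G and not on G.Z, I estimated that the pool G + G.Z kept 76.0%. Split in the ratio q, that made 18.1% G.Z. Gamma doubled B, while alpha left B alone and raised s, and the same reckoning gave 30.8% against 26.2%, so I chose gamma.

The forecast gave y 21%, above my figure, sat 21%, best gamma and yb 36%, holding that “Doubling the saturation concentration doubles the driving force”.

The simulation gave y 21.1%, sat 19.1%, best gamma (gain 15 percentage points, against 7.9 points for alpha) and yb 36.2%.

At 8.00 h this flask made Z 1.42 times as fast as it used it, each step taken net, and Z stood at 0.102 M, an s of 51.1%, above my 37.2%. There B·s was 0.429, and the reading of G.Z/G was 0.400. In the same flask read at 20 h, Z at 0.160 M gives q = 0.671, and with X at 47.6% the split pool gives 21.0%. The computed G.Z there is 21.4%.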